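The ratio to follow in the ochre flask is target made per partner charged.

| setting | ochre | red | flask |
|---|---|---|---|
| substrate | 10 mM | 10 mM | 10 mM |
| partner | 20 mM | 40 mM | 20.0 mM |
| free catalyst | 5 µM | 5 µM | 5.0 µM |
| remark | the very flask that is asked about, followed so far | run made earlier |  |
| time |  |  | 80 min |

| run | time / min | target / % | substrate / % |
|---|---|---|---|
| ochre | 4.00 | 40.0 | 60.1 |
| ochre | 8.00 | 42.9 | 56.6 |
| ochre | 20.0 | 44.7 | 56.0 |
| ochre | 50.0 | 43.4 | 57.2 |
| red | 0.500 | 10.3 | 89.0 |
| red | 1.00 | 20.0 | 79.6 |
| red | 2.50 | 42.2 | 57.6 |
| red | 6.00 | 60.4 | 39.6 |

(readings scatter by 0.5 percentage points)

- target, in percent of the substrate first charged, at 80 min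
- which option adds most target ("none" when 2 percentage points or less is all one gets) (Tuesday's / Thursday's / Monday's / Saturday's / none)
- target present, with what was taken out counted in, in percent of the substrate first charged, after Monday's
- target present, with what was taken out counted in, in percent of the substrate first charged, after Saturday's

- Tuesday's: at 80 min take out 90% of the target then present, then wait 80 min
- Thursday's: at 80 min add free catalyst, 100% of the amount charged, then wait 80 min
- Monday's: at 80 min add partner, 50.0% of the amount charged, then wait 80 min
- Saturday's: change nothing and wait 80 min more

- removed target is counted in
- additions bring no volume worth counting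

The ochre run stalls at a plateau read at 44.0% with 57.2% of the substrate still unconverted at its last reading, so substrate has not run short. But the red run, on twice the partner and the same catalyst, climbs past that level to 60.4%, so the catalyst charge can make more target. Partner is not read, so the reckoning made here is a judgement: partner charged is split between target and some unseen loss, and the stall in the ochre flask marks the end of that split. That gives the partner yield, target at the stop per partner charged, of 0.220. It is a reading, and the red run gives no second value, having shown no stop by its last reading. So this reckoning keeps the ochre flask near 44.0% at 80 min and expects no target from waiting, extra catalyst or removal. At the same partner yield, Monday's partner should bring about 22 percentage points, reaching 66.1%.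

The forecast stands close to this reckoning with 44% now and 44% after Saturday's, but differs with 55% after Monday's and Tuesday's as best, holding that “this looks like a true equilibrium rather than a dead catalyst”.

The ochre flask gives 43.7% now, 43.7% after Saturday's and 67.7% after Monday's, and the best option is Monday's.

    partner + catalyst intermediate A ⇌ catalyst intermediate B (K = 1800 L mol⁻¹, k = 1100 L mol⁻¹ s⁻¹)
    catalyst intermediate B → free catalyst + target (k = 25.0 s⁻¹)
    partner → decomposed reagent (k = 0.00920 s⁻¹)
    substrate + free catalyst → catalyst intermediate A (k = 1500 L mol⁻¹ s⁻¹)

In the ochre flask at 80.0 min, partner, charged at twice the substrate, stands at 0% of its charge and is the limiting reagent, with 15.6 mM of decomposed reagent beside 4.37 mM of target. Monday's charge returned 0.240 target per partner, against the 0.220 carried. That yield puts the neighbour flask, charged with 5.0 mM of partner, at 11.0% of target. It gives 15.6%, a partner yield of 0.313, with 3.44 mM of decomposed reagent and 84.3% of its substrate left.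

The runs were computed with constants of no real substance; scatter was added.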